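A direct plan would carry both 2-aminoimidazoles as imidazo[1,2-a]pyrimidines and free them with hydrazine at the very end.
It would set the stereocentre by hydrolase desymmetrisation of the prochiral dimethyl 3-(imidazo[1,2-a]pyrimidin-2-yl)glutarate A1 to the half-ester A2.
It would then grow ring A on the acid arm through the α-chloroaldehyde A3 and 2-aminopyrimidine, and add the alkenyl arm by Suzuki coupling.
Weakest would be the enzymatic desymmetrisation: sense and level of selection would rest only on analogy with 3-arylglutarates, and a polar, basic bicycle need not fit the aryl pocket.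
Next would be the α-chlorination and annulation of A3: the hydrogen at the stereocentre is heterobenzylic and β to chloride, so loss of HCl to a conjugated enal would erase the stereocentre.
Third, the malonate-based assembly of A1 and the later ester-to-aldehyde-to-carbamate adjustment would add many operations without adding complexity.

The target is, atom for atom, two copies of one N-acylated monomer, 2-amino-4-(3-aminopropenyl)imidazole: ring B keeps the (E)-alkene, while in the other copy the alkene has taken up H at the carbon next to CH2N and C5 of ring B at the carbon next to ring A. The route rests on that bond, stereocentre to ring B. One racemic (2-aminoimidazol-4-yl)carbinol, made from commercial 2-aminoimidazole, supplies both halves: fully protonated it dehydrates to the alkenyl nucleophile; paired with a chiral phosphate it ionises to a planar azafulvenium ion, which that nucleophile captures. One operation joins two unprotected rings, completes ring B and sets the stereocentre; enzyme, α-chloroaldehyde, chain assembly and ring unmasking all vanish.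

Key step: step 3

Assumption: the sense of induction of the chiral phosphate cannot be predicted. TRIP, 3,3′-bis(2,4,6-triisopropylphenyl)-1,1′-binaphthyl-2,2′-diyl hydrogen phosphate, would be taken as whichever enantiomer proves to give the (S) product.
Convention: 2-aminoimidazoles are written in one N–H tautomer. In a monomer, C4 is the ring carbon that bears the chain, C5 the free ring CH, N1 the nitrogen next to C5 and N3 the nitrogen next to C4. The azafulvenium ion 5 is one compound that carbinol 4 gives under two sets of conditions; it is numbered and entered at step 2, where it first forms, and step 3 refers to it by that number.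

Step 1
Reactants: 1 2-aminoimidazole hemisulfate; 2 3-phthalimidopropanal
Product: 4 rac-2-[3-(2-amino-1H-imidazol-4-yl)-3-hydroxypropyl]isoindoline-1,3-dione, via 2-aminoimidazole free base 3 (not isolated)
Conditions: 1 (1.5 equiv, i.e. 3 equiv of ring), NaOMe (3 equiv), MeOH, 0 °C, filter; then 2 (1 equiv), MeOH/THF, 23 °C, argon
Reagents that add atoms: none
Why: Hydroxyalkylation of 2-aminoimidazole with an aliphatic aldehyde: the free base reacts as a cyclic enediamine through C4(5) under neutral to weakly basic conditions, N-adducts are reversible hemiaminals, the excess of ring holds back 4,5-double addition, and the carbinol centre may be racemic because step 3 erases it.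

Step 2
Reactants: 4 rac-2-[3-(2-amino-1H-imidazol-4-yl)-3-hydroxypropyl]isoindoline-1,3-dione
Product: 6 2-[(E)-3-(2-amino-1H-imidazol-4-yl)prop-2-enyl]isoindoline-1,3-dione, via 2-amino-4-(3-phthalimidopropylidene)-4H-imidazol-1-ium ion 5 (not isolated)
Conditions: CF3CO2H (1.5 equiv), MeCN (0.01 M), reflux with the condensate passed over 3 Å MS; aq NaHCO3
Reagents that add atoms: none
Why: E1 dehydration of a heterobenzylic carbinol: with more than one equivalent of strong acid every aminoimidazole ring is N-protonated and no C-nucleophile is left, so ion 5 (reached by proton shift from ring nitrogen to hydroxyl) can only lose the neighbouring CH2 proton and should give the conjugated, thermodynamically preferred (E)-alkene, helped by dilution and water removal.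

Step 3
Reactants: 4 rac-2-[3-(2-amino-1H-imidazol-4-yl)-3-hydroxypropyl]isoindoline-1,3-dione; 6 2-[(E)-3-(2-amino-1H-imidazol-4-yl)prop-2-enyl]isoindoline-1,3-dione
Product: 7 2-[(3S)-3-(2-amino-1H-imidazol-4-yl)-3-[2-amino-5-[(E)-3-(1,3-dioxoisoindolin-2-yl)prop-1-enyl]-1H-imidazol-4-yl]propyl]isoindoline-1,3-dione
Conditions: TRIP (20 mol %, the enantiomer that delivers the 3S product), 6 (2 equiv, free base), 5 Å MS, CH2Cl2/THF 4:1, 0 °C; 4 (free base) added over 12 h; excess 6 recovered
Reagents that add atoms: none
Why: Proposed new method: the acid is taken up as the 2-aminoimidazolium phosphate of 4, a proton shift from ring nitrogen to hydroxyl lets water leave under the push of N1 through C5=C4, and both enantiomers of 4 collapse to the same planar azafulvenium (vinylogous iminium) ion 5 already met in step 2, which here has the chiral phosphate as counter-ion and stays hydrogen-bonded to it through N1–H and 2-NH2. C5 of free-base 6, the β-carbon of its cyclic enediamine N3–C4=C5, adds to the exocyclic carbon of 5, and the phosphate takes the C5 proton, which restores ring B and returns the acid. The closest known reaction type is the chiral-phosphoric-acid-catalysed enantioconvergent substitution of racemic indol-3-yl and pyrrol-2-yl carbinols by indoles and pyrroles through alkylideneindoleninium or azafulvenium phosphate ion pairs, and counter-anion-directed catalysis with ammonium phosphates shows that basic nitrogen does not switch such an anion off, but 2-aminoimidazolyl carbinols have not been used in it. No ring is closed; the single new stereocentre is controlled by the phosphate, which bridges the N–H of 5 and the N1–H of 6 and leaves one face of the exocyclic C=C open between its 2,4,6-triisopropylphenyl groups, while the chain of 5 should lie on the side of N3, which bears no hydrogen, so that one ion geometry is offered. Site selectivity for C5 of 6 over its alkene terminus and its nitrogen atoms is secured because only attack through C5 gives a σ-complex whose charge is spread over the whole guanidine unit, whereas N-adducts are aminals that ionise again. Chemoselectivity is secured by slow addition of 4 to an excess of 6 (4 cannot compete as nucleophile, and proton loss from 5 only makes more 6), by the branched substituent that shields the free C5–H of ring A in 7 from a second alkylation, and by the low acidity of an aminoimidazolium phosphate, which at 0 °C should not C-protonate the alkene of 6 or 7, so that 5 arises from 4 alone.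

Step 4
Reactants: 7 2-[(3S)-3-(2-amino-1H-imidazol-4-yl)-3-[2-amino-5-[(E)-3-(1,3-dioxoisoindolin-2-yl)prop-1-enyl]-1H-imidazol-4-yl]propyl]isoindoline-1,3-dione
Product: 8 (3S)-3-(2-amino-1H-imidazol-4-yl)-3-[2-amino-5-[(E)-3-aminoprop-1-enyl]-1H-imidazol-4-yl]propan-1-amine
Conditions: N2H4·H2O (8 equiv), degassed EtOH, 60 °C, argon; filter, evaporate to dryness until all hydrazine is gone
Reagents that add atoms: none
Why: Ing–Manske hydrazinolysis (Gabriel synthesis) frees both primary amines in one operation; the electron-rich rings, the stereocentre (no acidic C–H) and, with air excluded so that no diimide forms, the (E)-alkene should be left alone.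

Step 5
Reactants: 9 2,2,2-trichloro-1-(1H-pyrrol-2-yl)ethanone
Product: 10 2,2,2-trichloro-1-(4,5-dibromo-1H-pyrrol-2-yl)ethanone
Conditions: Br2 (2.05 equiv), AcOH, 23 °C
Reagents that add atoms: bromine, BrBr
Why: Electrophilic aromatic bromination of a 2-acylpyrrole, which goes to C4 and then to C5.

Step 6
Reactants: 8 (3S)-3-(2-amino-1H-imidazol-4-yl)-3-[2-amino-5-[(E)-3-aminoprop-1-enyl]-1H-imidazol-4-yl]propan-1-amine; 10 2,2,2-trichloro-1-(4,5-dibromo-1H-pyrrol-2-yl)ethanone
Product: 11 N-[(3S)-3-(2-amino-1H-imidazol-4-yl)-3-[2-amino-5-[(E)-3-[(4,5-dibromo-1H-pyrrole-2-carbonyl)amino]prop-1-enyl]-1H-imidazol-4-yl]propyl]-4,5-dibromo-1H-pyrrole-2-carboxamide (target)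
Conditions: 10 (2.1 equiv), DMF, 23 °C, argon; reversed-phase chromatography (H2O/MeOH)
Reagents that add atoms: none
Why: Haloform-type acyl transfer from the trichloromethyl ketone acylates the two primary aliphatic amines, while the 2-amino groups (part of a guanidine π-system) and the pyrrole N–H are too weakly nucleophilic to compete, so neither protection nor a coupling agent is needed.

**Compound list**
1 | 2-aminoimidazole hemisulfate | Nc1ncc[nH]1.Nc1ncc[nH]1.OS(=O)(=O)O | starting material
2 | 3-(1,3-dioxoisoindolin-2-yl)propanal (3-phthalimidopropanal) | O=CCCN1C(=O)c2ccccc2C1=O | starting material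
3 | 1H-imidazol-2-amine (free base, not isolated) | Nc1ncc[nH]1 | intermediate
4 | rac-2-[3-(2-amino-1H-imidazol-4-yl)-3-hydroxypropyl]isoindoline-1,3-dione | Nc1ncc(C(O)CCN2C(=O)c3ccccc3C2=O)[nH]1 | intermediate
5 | 2-amino-4-[3-(1,3-dioxoisoindolin-2-yl)propylidene]-4H-imidazol-1-ium (azafulvenium ion, not isolated; formed from 4 in step 2 with trifluoroacetate as counter-ion, and formed from 4 again in the flask of step 3 with the chiral phosphate as counter-ion) | NC1=NC(=CCCN2C(=O)c3ccccc3C2=O)C=[NH+]1 | intermediate
6 | 2-[(E)-3-(2-amino-1H-imidazol-4-yl)prop-2-enyl]isoindoline-1,3-dione | Nc1ncc(/C=C/CN2C(=O)c3ccccc3C2=O)[nH]1 | intermediate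
7 | 2-[(3S)-3-(2-amino-1H-imidazol-4-yl)-3-[2-amino-5-[(E)-3-(1,3-dioxoisoindolin-2-yl)prop-1-enyl]-1H-imidazol-4-yl]propyl]isoindoline-1,3-dione | Nc1ncc([C@H](CCN2C(=O)c3ccccc3C2=O)c2[nH]c(N)nc2/C=C/CN2C(=O)c3ccccc3C2=O)[nH]1 | intermediate
8 | (3S)-3-(2-amino-1H-imidazol-4-yl)-3-[2-amino-5-[(E)-3-aminoprop-1-enyl]-1H-imidazol-4-yl]propan-1-amine | Nc1ncc([C@H](CCN)c2[nH]c(N)nc2/C=C/CN)[nH]1 | intermediate
9 | 2,2,2-trichloro-1-(1H-pyrrol-2-yl)ethanone | O=C(c1ccc[nH]1)C(Cl)(Cl)Cl | starting material
10 | 2,2,2-trichloro-1-(4,5-dibromo-1H-pyrrol-2-yl)ethanone | O=C(c1cc(Br)c(Br)[nH]1)C(Cl)(Cl)Cl | intermediate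
11 | CID11411715, (S)-configured | Nc1ncc([C@H](CCNC(=O)c2cc(Br)c(Br)[nH]2)c2[nH]c(N)nc2/C=C/CNC(=O)c2cc(Br)c(Br)[nH]2)[nH]1 | target

**Totals**
Total steps: 6. Longest linear sequence: 5 (steps 1, 2, 3, 4, 6).

**Steps most likely to fail**

Step 3 (key step). Facial selectivity may be poor, because the many N–H donors of both partners compete for the phosphate and loosen the ion pair. The fallback uses known chemistry and sets out from 4 and 6. The union would be run without stereocontrol under an achiral acid (diphenyl phosphate or acetic acid). This is the ordinary acid-promoted condensation of a heteroaryl carbinol with a second electron-rich azole, the reaction type that gives dipyrromethanes and bis(indolyl)alkanes, and 2-aminoimidazole is also C-alkylated by stabilised cations in this way. It would give the racemic bis-phthalimide F1. Preparative chromatography on a chiral stationary phase would then separate it into 7 and the (R)-enantiomer F2; the lipophilic phthalimides make this the best stage for a resolution. The route is rejoined at 7.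

Step 2. The cation may be intercepted by traces of unprotonated ring before it loses a proton, so that oligomers form, or rehydration may hold the equilibrium back. In the fallback the alkene would be made last instead of first, setting out from 4 alone. The conditions of step 3 would be applied at higher concentration without a second partner, so that C5 of one molecule of 4 captures ion 5 formed from another, which would give the hydroxy dimer F3 (both carbinol epimers). The remaining carbinol of F3 lies next to the new branched substituent. After full protonation (CF3CO2H, MeCN, warm) its cation would be shielded from nucleophiles and could only lose a proton, which gives 7. The route is rejoined at 7, and compound 6 is then not needed.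

Step 1. The weakly basic medium may trigger β-elimination of phthalimide from the aldehyde, and the addition may stall at reversible N-hemiaminals. The fallback replaces the carbonyl addition by a three-component Mannich-type condensation under neutral to weakly acidic conditions, setting out from 2 and 3. The two would be condensed with 1H-benzotriazole (1 equiv, toluene/THF, water removal) to give the benzotriazole adduct F4. Protonation of F4 would expel benzotriazole and give the same ion directly, so F4 would take the place of 4 in steps 2 and 3. The route is rejoined at 5.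

**Further compounds**
F1 | step 3 | rac-2-[3-(2-amino-1H-imidazol-4-yl)-3-[2-amino-5-[(E)-3-(1,3-dioxoisoindolin-2-yl)prop-1-enyl]-1H-imidazol-4-yl]propyl]isoindoline-1,3-dione | Nc1ncc(C(CCN2C(=O)c3ccccc3C2=O)c2[nH]c(N)nc2/C=C/CN2C(=O)c3ccccc3C2=O)[nH]1
F2 | step 3 | 2-[(3R)-3-(2-amino-1H-imidazol-4-yl)-3-[2-amino-5-[(E)-3-(1,3-dioxoisoindolin-2-yl)prop-1-enyl]-1H-imidazol-4-yl]propyl]isoindoline-1,3-dione | Nc1ncc([C@@H](CCN2C(=O)c3ccccc3C2=O)c2[nH]c(N)nc2/C=C/CN2C(=O)c3ccccc3C2=O)[nH]1
F3 | step 2 | 2-[(3S)-3-(2-amino-1H-imidazol-4-yl)-3-[2-amino-5-[(1RS)-3-(1,3-dioxoisoindolin-2-yl)-1-hydroxypropyl]-1H-imidazol-4-yl]propyl]isoindoline-1,3-dione | Nc1ncc([C@H](CCN2C(=O)c3ccccc3C2=O)c2[nH]c(N)nc2C(O)CCN2C(=O)c3ccccc3C2=O)[nH]1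
F4 | step 1 | rac-2-[3-(2-amino-1H-imidazol-4-yl)-3-(benzotriazol-1-yl)propyl]isoindoline-1,3-dione | Nc1ncc(C(CCN2C(=O)c3ccccc3C2=O)n2nnc3ccccc32)[nH]1
A1 | direct plan | dimethyl 3-(imidazo[1,2-a]pyrimidin-2-yl)pentanedioate | COC(=O)CC(CC(=O)OC)c1cn2cccnc2n1
A2 | direct plan | (3R)-3-(imidazo[1,2-a]pyrimidin-2-yl)-5-methoxy-5-oxopentanoic acid | COC(=O)C[C@@H](CC(=O)O)c1cn2cccnc2n1
A3 | direct plan | methyl (3R,4RS)-3-(3-bromoimidazo[1,2-a]pyrimidin-2-yl)-4-chloro-5-oxopentanoate | COC(=O)C[C@@H](C(Cl)C=O)c1nc2ncccn2c1Br
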